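**Plan**

1. Retrosynthesis: after removal of three MOM ethers, ring C of the flavanone is cut at two bonds at once, O1–C8a and C4–C4a. This separates ring A as an aryne from a ring B chain that already holds O1, C2, C3 and C4 (a β-oxygenated ester).
2. The feature that allows this: O1 and the C4 carbonyl sit on neighbouring carbons (C8a, C4a) of ring A. The C5 oxygen lies next to C4a and the C8 prenyl group next to C8a, so a C4a≡C8a aryne is polarised for oxygen attack at C8a and acylation at C4a. C8a is a phloroglucinol carbon, so its phenol can serve as the triflate leaving group.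
3. Ring B fragment (steps 1–6), from 4-hydroxy-2-methoxyacetophenone: aromatic Claisen rearrangement of the prenyl ether installs the 1,1-dimethylallyl group; Claisen condensation, asymmetric transfer hydrogenation and O-silylation give the (S)-β-silyloxy ester.
4. Ring A fragment (steps 7–12), from phloroglucinol: O-(1,1-dimethylallyl)ation and Claisen rearrangement give the ortho-prenyl phenol; carbamate-directed ortho-silylation and triflation give the 2-(trimethylsilyl)aryl triflate.
5. Union (step 13): fluoride unmasks alkoxide and aryne together, and addition followed by intramolecular acylation closes ring C. The helpers (O-silyl, C-silyl, triflate, ester methoxide) leave in this step; acid removes the MOM ethers in step 14.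
6. Stereochemistry: the only stereocenter, C2 (S), comes from the Noyori transfer hydrogenation in step 5 and is carried into ring C with retention, because its C–O bond is never broken.

Key step: step 13

Remark: flavanone numbering is used (O1, C2, C3, C4, C4a, C5 to C8, C8a; ring B primed); the target's stereocenter is (2S); tert-butyl 2-methylbut-3-en-2-yl carbonate is taken as a purchasable reagent (otherwise one step from 2-methylbut-3-en-2-ol and Boc2O).

**Route**

Step 1
Reactants: 1 1-(4-hydroxy-2-methoxyphenyl)ethan-1-one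
Product: 2 1-[2-methoxy-4-(3-methylbut-2-en-1-yloxy)phenyl]ethan-1-one
Conditions: prenyl bromide, K2CO3, acetone, reflux
Reagents that add atoms: prenyl bromide (1-bromo-3-methylbut-2-ene), CC(C)=CCBr
Why: Williamson ether synthesis: the single phenol, made more acidic by the para acetyl group, is deprotonated by K2CO3 and alkylated at oxygen by the primary allylic bromide without enolization of the ketone.

Step 2
Reactants: 2 1-[2-methoxy-4-(3-methylbut-2-en-1-yloxy)phenyl]ethan-1-one
Product: 3 1-[4-hydroxy-2-methoxy-5-(2-methylbut-3-en-2-yl)phenyl]ethan-1-one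
Conditions: EtOH/H2O (4:1), 130 °C, sealed tube
Reagents that add atoms: none
Why: Aromatic Claisen rearrangement ([3,3]-sigmatropic): the prenyl group is transferred with allylic inversion to the ortho carbon C5 (C3 lies between two oxygens and is more hindered, the para position carries the acetyl group), rearomatization gives the ortho-(1,1-dimethylallyl)phenol, and the aqueous medium accelerates the shift so that a temperature below that of the abnormal Claisen pathway should suffice.

Step 3
Reactants: 3 1-[4-hydroxy-2-methoxy-5-(2-methylbut-3-en-2-yl)phenyl]ethan-1-one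
Product: 4 1-[2-methoxy-4-(methoxymethoxy)-5-(2-methylbut-3-en-2-yl)phenyl]ethan-1-one
Conditions: MOMCl, K2CO3, acetone, rt
Reagents that add atoms: chloromethyl methyl ether (MOMCl), COCCl
Why: Williamson-type O-alkylation with MOMCl gives an acetal that should withstand NaH, formate reduction, fluoride and the aryne, and that blocks the phenol as a competing nucleophile in step 13.

Step 4
Reactants: 4 1-[2-methoxy-4-(methoxymethoxy)-5-(2-methylbut-3-en-2-yl)phenyl]ethan-1-one
Product: 5 methyl 3-[2-methoxy-4-(methoxymethoxy)-5-(2-methylbut-3-en-2-yl)phenyl]-3-oxopropanoate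
Conditions: NaH, dimethyl carbonate, THF, reflux; then AcOH
Reagents that add atoms: dimethyl carbonate, COC(=O)OC
Why: Crossed Claisen condensation: the ketone enolate is acylated by the non-enolizable dimethyl carbonate and the equilibrium is pulled forward by deprotonation of the β-keto ester formed.

Step 5
Reactants: 5 methyl 3-[2-methoxy-4-(methoxymethoxy)-5-(2-methylbut-3-en-2-yl)phenyl]-3-oxopropanoate
Product: 6 methyl (3S)-3-hydroxy-3-[2-methoxy-4-(methoxymethoxy)-5-(2-methylbut-3-en-2-yl)phenyl]propanoate
Conditions: RuCl(p-cymene)[(S,S)-TsDPEN] (1 mol %), HCO2H/Et3N (5:2), 40 °C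
Reagents that add atoms: none
Why: Noyori asymmetric transfer hydrogenation: the ruthenium hydride with its N–H transfers hydride and proton to the aryl ketone through a six-membered outer-sphere transition state in which the ring B arene lies against the cymene ligand (CH/π contact), so the (S,S)-ligand should give the (S)-alcohol as it does with acetophenones, and the vinyl group and the ester are not reduced.

Step 6
Reactants: 6 methyl (3S)-3-hydroxy-3-[2-methoxy-4-(methoxymethoxy)-5-(2-methylbut-3-en-2-yl)phenyl]propanoate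
Product: 7 methyl (3S)-3-[2-methoxy-4-(methoxymethoxy)-5-(2-methylbut-3-en-2-yl)phenyl]-3-(trimethylsilyloxy)propanoate
Conditions: 1-(trimethylsilyl)imidazole, CH2Cl2, rt
Reagents that add atoms: 1-(trimethylsilyl)imidazole, C[Si](C)(C)n1ccnc1
Why: O-silylation (silyl transfer from the N-silylimidazole to the secondary alcohol) gives a proton-free precursor of the alkoxide that fluoride can unmask in step 13.

Step 7
Reactants: 8 phloroglucinol (benzene-1,3,5-triol)
Product: 9 3,5-bis(methoxymethoxy)phenol
Conditions: MOMCl (2 equiv), K2CO3, acetone, 0 °C → rt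
Reagents that add atoms: chloromethyl methyl ether (MOMCl), COCCl
Why: Williamson-type O-alkylation under statistical control: two of the three equivalent phenols are capped, and the bis-ether should be separable by chromatography from the mono-ether (which can be returned to the reaction) and the tris-ether.

Step 8
Reactants: 9 3,5-bis(methoxymethoxy)phenol
Product: 10 1,3-bis(methoxymethoxy)-5-(2-methylbut-3-en-2-yloxy)benzene
Conditions: tert-butyl 2-methylbut-3-en-2-yl carbonate, Pd(PPh3)4 (cat.), THF, 0 °C
Reagents that add atoms: tert-butyl 2-methylbut-3-en-2-yl carbonate, C=CC(C)(C)OC(=O)OC(C)(C)C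
Why: Tsuji–Trost allylic etherification: zerovalent palladium ionizes the tertiary carbonate, loss of CO2 gives tert-butoxide that deprotonates the phenol, and under kinetic control at low temperature the phenoxide should attack the more substituted terminus of the 1,1-dimethylallyl palladium complex to give the tertiary ether.

Step 9
Reactants: 10 1,3-bis(methoxymethoxy)-5-(2-methylbut-3-en-2-yloxy)benzene
Product: 11 3,5-bis(methoxymethoxy)-2-(3-methylbut-2-en-1-yl)phenol
Conditions: toluene, 110 °C
Reagents that add atoms: none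
Why: Aromatic Claisen rearrangement ([3,3]-sigmatropic) of the 1,1-dimethylallyl ether: the allyl unit arrives inverted, as a prenyl group, at one of the two equivalent ortho carbons, and tautomerization leaves the free phenol next to it, which marks this oxygen as the later triflate.

Step 10
Reactants: 11 3,5-bis(methoxymethoxy)-2-(3-methylbut-2-en-1-yl)phenol
Product: 12 3,5-bis(methoxymethoxy)-2-(3-methylbut-2-en-1-yl)phenyl N-(propan-2-yl)carbamate
Conditions: i-PrNCO, Et3N (cat.), CH2Cl2, rt
Reagents that add atoms: isopropyl isocyanate, CC(C)N=C=O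
Why: Addition of the phenol to the isocyanate (carbamoylation) installs the strongest oxygen-based directing group for ortho-metalation, which can later be removed under mild amine conditions.

Step 11
Reactants: 12 3,5-bis(methoxymethoxy)-2-(3-methylbut-2-en-1-yl)phenyl N-(propan-2-yl)carbamate
Product: 16 3,5-bis(methoxymethoxy)-2-(3-methylbut-2-en-1-yl)-6-(trimethylsilyl)phenyl N-(propan-2-yl)carbamate, via N-TBS carbamate 13 (not isolated), via aryllithium 14 (not isolated), via N-TBS C-TMS carbamate 15 (not isolated)
Conditions: TBSOTf, TMEDA, Et2O, 0 °C → rt; n-BuLi, TMEDA, −78 °C; TMSCl, −78 °C → rt; aq. NaHSO4 (brief, 0 °C)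
Reagents that add atoms: chlorotrimethylsilane (TMSCl), C[Si](C)(C)Cl
Why: Directed ortho-metalation: after N-silylation in the flask (which prevents N–H deprotonation and loss of isocyanate) the carbamate and the neighbouring MOM ether should together direct n-BuLi to C6, the only ring C–H ortho to the carbamate, TMSCl traps the aryllithium, and the N-silyl group is lost on aqueous work-up.

Step 12
Reactants: 16 3,5-bis(methoxymethoxy)-2-(3-methylbut-2-en-1-yl)-6-(trimethylsilyl)phenyl N-(propan-2-yl)carbamate
Product: 18 3,5-bis(methoxymethoxy)-2-(3-methylbut-2-en-1-yl)-6-(trimethylsilyl)phenyl trifluoromethanesulfonate, via phenol 17 (not isolated)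
Conditions: Et2NH, DBU, MeCN, 40 °C; then PhNTf2, rt
Reagents that add atoms: N-phenylbis(trifluoromethanesulfonimide) (PhNTf2), O=S(=O)(N(c1ccccc1)S(=O)(=O)C(F)(F)F)C(F)(F)F
Why: Base-induced carbamate cleavage (E1cB loss of isopropyl isocyanate, trapped by Et2NH as a urea) frees the phenoxide, which is sulfonylated at oxygen by PhNTf2 in the same flask, a known one-flask route to 2-(trimethylsilyl)aryl triflates.

Step 13
Reactants: 7 methyl (3S)-3-[2-methoxy-4-(methoxymethoxy)-5-(2-methylbut-3-en-2-yl)phenyl]-3-(trimethylsilyloxy)propanoate; 18 3,5-bis(methoxymethoxy)-2-(3-methylbut-2-en-1-yl)-6-(trimethylsilyl)phenyl trifluoromethanesulfonate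
Product: 21 (2S)-5,7-bis(methoxymethoxy)-2-[2-methoxy-4-(methoxymethoxy)-5-(2-methylbut-3-en-2-yl)phenyl]-8-(3-methylbut-2-en-1-yl)-2,3-dihydro-4H-chromen-4-one, via potassium alkoxide 19 (not isolated), via aryne 20 (not isolated)
Conditions: 7 (1 equiv), 18 (1.2 equiv), KF, 18-crown-6, DME, −20 °C → rt
Reagents that add atoms: none
Why: Proposed new method: fluoride cleaves the O–Si bond of 7 and the C–Si bond of 18, so that alkoxide 19 and aryne 20 (triple bond between C4a and C8a) arise together in an aprotic medium; 19 adds through oxygen to C8a, and the carbanion left at C4a attacks the methyl ester of the same molecule and expels methoxide, which forms O1–C8a and C4–C4a in one operation and ring C with them. The closest known reaction type is the fluoride-induced annulation of 2-(trimethylsilyl)aryl triflates with methyl salicylates to xanthones (phenoxide addition to the aryne, then acyl substitution by the aryl anion), together with the known O-arylation of aliphatic alcohols by arynes; new here are the secondary alkoxide and the enolizable aliphatic ester. Ring C closes in the 6-exo-trig mode, by attack of the C4a carbanion on the ester carbonyl. No new stereocenter forms, and C2 keeps the (S) configuration of 7 because its C–O bond is not touched and because the methoxide set free is captured at silicon as MeOSiMe3, so that no base strong enough for E1cB opening of ring C should build up. The step needs addition to one end of an unsymmetrical aryne, and the MOM-protected oxygen at C5, next to C4a, secures it: by its inductive pull and the resulting distortion of the aryne it sends nucleophiles to the far carbon C8a and leaves the carbanion ortho to oxygen. It also needs acylation of the carbanion to win over protonation, which the absence of any O–H donor secures (silyl ether in place of the alcohol, no acetonitrile), while the C8 prenyl group is held too close to C8a for an intramolecular ene reaction.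

Step 14
Reactants: 21 (2S)-5,7-bis(methoxymethoxy)-2-[2-methoxy-4-(methoxymethoxy)-5-(2-methylbut-3-en-2-yl)phenyl]-8-(3-methylbut-2-en-1-yl)-2,3-dihydro-4H-chromen-4-one
Product: 22 (2S)-5,7-dihydroxy-2-[4-hydroxy-2-methoxy-5-(2-methylbut-3-en-2-yl)phenyl]-8-(3-methylbut-2-en-1-yl)-2,3-dihydro-4H-chromen-4-one
Conditions: 3 M aq. HCl, MeOH, 40 °C
Reagents that add atoms: none
Why: Acid-catalysed acetal cleavage (methanolysis of the three aryl MOM ethers), the usual last step for prenylated flavonoids: under dilute acid at mild temperature the prenyl and 1,1-dimethylallyl groups should not cyclize onto the neighbouring phenols, and C2 is not at risk because retro-oxa-Michael opening of flavanones needs base.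

**Compound list**

1 | 1-(4-hydroxy-2-methoxyphenyl)ethan-1-one | CC(=O)c1ccc(O)cc1OC | starting material
2 | 1-[2-methoxy-4-(3-methylbut-2-en-1-yloxy)phenyl]ethan-1-one | CC(=O)c1ccc(OCC=C(C)C)cc1OC | intermediate
3 | 1-[4-hydroxy-2-methoxy-5-(2-methylbut-3-en-2-yl)phenyl]ethan-1-one | CC(=O)c1cc(C(C)(C)C=C)c(O)cc1OC | intermediate
4 | 1-[2-methoxy-4-(methoxymethoxy)-5-(2-methylbut-3-en-2-yl)phenyl]ethan-1-one | CC(=O)c1cc(C(C)(C)C=C)c(OCOC)cc1OC | intermediate
5 | methyl 3-[2-methoxy-4-(methoxymethoxy)-5-(2-methylbut-3-en-2-yl)phenyl]-3-oxopropanoate | COC(=O)CC(=O)c1cc(C(C)(C)C=C)c(OCOC)cc1OC | intermediate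
6 | methyl (3S)-3-hydroxy-3-[2-methoxy-4-(methoxymethoxy)-5-(2-methylbut-3-en-2-yl)phenyl]propanoate | C=CC(C)(C)c1cc([C@@H](O)CC(=O)OC)c(OC)cc1OCOC | intermediate
7 | methyl (3S)-3-[2-methoxy-4-(methoxymethoxy)-5-(2-methylbut-3-en-2-yl)phenyl]-3-(trimethylsilyloxy)propanoate | C=CC(C)(C)c1cc([C@@H](O[Si](C)(C)C)CC(=O)OC)c(OC)cc1OCOC | intermediate
8 | phloroglucinol (benzene-1,3,5-triol) | Oc1cc(O)cc(O)c1 | starting material
9 | 3,5-bis(methoxymethoxy)phenol | COCOc1cc(O)cc(OCOC)c1 | intermediate
10 | 1,3-bis(methoxymethoxy)-5-(2-methylbut-3-en-2-yloxy)benzene | C=CC(C)(C)Oc1cc(OCOC)cc(OCOC)c1 | intermediate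
11 | 3,5-bis(methoxymethoxy)-2-(3-methylbut-2-en-1-yl)phenol | CC(C)=CCc1c(O)cc(OCOC)cc1OCOC | intermediate
12 | 3,5-bis(methoxymethoxy)-2-(3-methylbut-2-en-1-yl)phenyl N-(propan-2-yl)carbamate | CC(C)=CCc1c(OC(=O)NC(C)C)cc(OCOC)cc1OCOC | intermediate
13 | 3,5-bis(methoxymethoxy)-2-(3-methylbut-2-en-1-yl)phenyl N-(tert-butyldimethylsilyl)-N-(propan-2-yl)carbamate | CC(C)=CCc1c(OC(=O)N(C(C)C)[Si](C)(C)C(C)(C)C)cc(OCOC)cc1OCOC | intermediate (not isolated)
14 | C6-lithio derivative of 13 | CC(C)=CCc1c(OC(=O)N(C(C)C)[Si](C)(C)C(C)(C)C)c([Li])c(OCOC)cc1OCOC | intermediate (not isolated)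
15 | 3,5-bis(methoxymethoxy)-2-(3-methylbut-2-en-1-yl)-6-(trimethylsilyl)phenyl N-(tert-butyldimethylsilyl)-N-(propan-2-yl)carbamate | CC(C)=CCc1c(OC(=O)N(C(C)C)[Si](C)(C)C(C)(C)C)c([Si](C)(C)C)c(OCOC)cc1OCOC | intermediate (not isolated)
16 | 3,5-bis(methoxymethoxy)-2-(3-methylbut-2-en-1-yl)-6-(trimethylsilyl)phenyl N-(propan-2-yl)carbamate | CC(C)=CCc1c(OC(=O)NC(C)C)c([Si](C)(C)C)c(OCOC)cc1OCOC | intermediate
17 | 3,5-bis(methoxymethoxy)-2-(3-methylbut-2-en-1-yl)-6-(trimethylsilyl)phenol | CC(C)=CCc1c(O)c([Si](C)(C)C)c(OCOC)cc1OCOC | intermediate (not isolated)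
18 | 3,5-bis(methoxymethoxy)-2-(3-methylbut-2-en-1-yl)-6-(trimethylsilyl)phenyl trifluoromethanesulfonate | CC(C)=CCc1c(OS(=O)(=O)C(F)(F)F)c([Si](C)(C)C)c(OCOC)cc1OCOC | intermediate
19 | potassium (1S)-3-methoxy-1-[2-methoxy-4-(methoxymethoxy)-5-(2-methylbut-3-en-2-yl)phenyl]-3-oxopropan-1-olate | C=CC(C)(C)c1cc([C@@H]([O-])CC(=O)OC)c(OC)cc1OCOC.[K+] | intermediate (not isolated)
20 | 1,2-didehydro-3,5-bis(methoxymethoxy)-6-(3-methylbut-2-en-1-yl)benzene (aryne) | CC(C)=CCC1=C(OCOC)C=C(OCOC)C#C1 | intermediate (not isolated)
21 | (2S)-5,7-bis(methoxymethoxy)-2-[2-methoxy-4-(methoxymethoxy)-5-(2-methylbut-3-en-2-yl)phenyl]-8-(3-methylbut-2-en-1-yl)-2,3-dihydro-4H-chromen-4-one | C=CC(C)(C)c1cc([C@@H]2CC(=O)c3c(OCOC)cc(OCOC)c(CC=C(C)C)c3O2)c(OC)cc1OCOC | intermediate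
22 | (2S)-5,7-dihydroxy-2-[4-hydroxy-2-methoxy-5-(2-methylbut-3-en-2-yl)phenyl]-8-(3-methylbut-2-en-1-yl)-2,3-dihydro-4H-chromen-4-one | C=CC(C)(C)c1cc([C@@H]2CC(=O)c3c(O)cc(O)c(CC=C(C)C)c3O2)c(OC)cc1O | target

**Step count and risks**

Total step count: 14. Longest linear sequence: 8 steps (steps 1–6, 13, 14; the ring A branch, steps 7–12, 13, 14, is equally long).

Steps most likely to fail:

1. Step 13 (proposed new method). What may go wrong:
   - protonation or internal α-deprotonation of the C4a carbanion before it reaches the ester;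
   - base-induced elimination of the benzylic oxygen from the silyloxy ester;
   - retro-oxa-Michael opening of ring C in the basic fluoride medium, with loss of configuration at C2;
   - consumption of the aryne by solvent or methoxide.

   Fallback (known chemistry, sets out from 6 and 18, comes back at 21): the two fragments are joined by the known insertion of an aryne into the C–O bond of a carboxylic acid, which forms the same O–C8a and C4–C4a bonds but gives up the stereocenter. Compound 6 is dehydrated (MsCl, Et3N; then DBU) to methyl (2E)-3-[2-methoxy-4-(methoxymethoxy)-5-(2-methylbut-3-en-2-yl)phenyl]prop-2-enoate F1 and saponified (LiOH, THF/H2O) to (2E)-3-[2-methoxy-4-(methoxymethoxy)-5-(2-methylbut-3-en-2-yl)phenyl]prop-2-enoic acid F2. F2 and 18 with CsF in THF (125 °C, sealed tube) should give, by carboxylate addition at C8a and acyl shift from oxygen to C4a, (2E)-1-[2-hydroxy-4,6-bis(methoxymethoxy)-3-(3-methylbut-2-en-1-yl)phenyl]-3-[2-methoxy-4-(methoxymethoxy)-5-(2-methylbut-3-en-2-yl)phenyl]prop-2-en-1-one F3. NaOAc in EtOH at reflux closes ring C by oxa-Michael addition to racemic 5,7-bis(methoxymethoxy)-2-[2-methoxy-4-(methoxymethoxy)-5-(2-methylbut-3-en-2-yl)phenyl]-8-(3-methylbut-2-en-1-yl)-2,3-dihydro-4H-chromen-4-one F4. Preparative HPLC on a chiral stationary phase separates 21 from its (2R)-enantiomer F5, which can be returned to F4 by base-induced ring opening and reclosure.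

2. Step 11. What may go wrong:
   - deprotonation at the allylic and benzylic CH2 of the prenyl group next to the carbamate (followed by carbamoyl migration) instead of at C6;
   - deprotonation at C4 between the two MOM ethers;
   - attack of the silyl triflate on the MOM acetals.

   Fallback (sets out from 9, comes back at 17): silicon is introduced before the prenyl group. Compound 9 with i-PrNCO and Et3N gives 3,5-bis(methoxymethoxy)phenyl N-(propan-2-yl)carbamate F6. The same N-silylation, lithiation and TMSCl sequence (no allylic CH2 present, both carbons ortho to the carbamate equivalent) gives 3,5-bis(methoxymethoxy)-2-(trimethylsilyl)phenyl N-(propan-2-yl)carbamate F7. Et2NH and DBU in MeCN free 3,5-bis(methoxymethoxy)-2-(trimethylsilyl)phenol F8. Pd(PPh3)4 with tert-butyl 2-methylbut-3-en-2-yl carbonate gives trimethyl[2,4-bis(methoxymethoxy)-6-(2-methylbut-3-en-2-yloxy)phenyl]silane F9. Its Claisen rearrangement (toluene, 110 °C) can only go to the one free ortho carbon and gives 17, which is isolated and triflated (PhNTf2, DBU) to 18 as in the second half of step 12.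

3. Step 14. What may go wrong:
   - acid-catalysed cyclization of the prenyl group onto the C7 hydroxyl (chroman formation) or of the 1,1-dimethylallyl group onto the C4' hydroxyl;
   - slow acid-induced opening of ring C on prolonged heating.

   Fallback (sets out from 21, comes back at 22): the protecting group is exchanged in place without protic acid and then removed with fluoride. TESOTf and 2,2'-bipyridyl in CH2Cl2 at 0 °C should convert the three aryl MOM ethers into (2S)-2-[2-methoxy-5-(2-methylbut-3-en-2-yl)-4-(triethylsilyloxy)phenyl]-8-(3-methylbut-2-en-1-yl)-5,7-bis(triethylsilyloxy)-2,3-dihydro-4H-chromen-4-one F10. Buffered fluoride (Bu4NF/AcOH, THF, 0 °C) then cleaves the silyl ethers (and any silyl enol ether formed at C4) to give 22.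

**Further compounds**

F1 | step 13 | methyl (2E)-3-[2-methoxy-4-(methoxymethoxy)-5-(2-methylbut-3-en-2-yl)phenyl]prop-2-enoate | COC(=O)/C=C/c1cc(C(C)(C)C=C)c(OCOC)cc1OC
F2 | step 13 | (2E)-3-[2-methoxy-4-(methoxymethoxy)-5-(2-methylbut-3-en-2-yl)phenyl]prop-2-enoic acid | OC(=O)/C=C/c1cc(C(C)(C)C=C)c(OCOC)cc1OC
F3 | step 13 | (2E)-1-[2-hydroxy-4,6-bis(methoxymethoxy)-3-(3-methylbut-2-en-1-yl)phenyl]-3-[2-methoxy-4-(methoxymethoxy)-5-(2-methylbut-3-en-2-yl)phenyl]prop-2-en-1-one | C=CC(C)(C)c1cc(/C=C/C(=O)c2c(O)c(CC=C(C)C)c(OCOC)cc2OCOC)c(OC)cc1OCOC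
F4 | step 13 | racemic 5,7-bis(methoxymethoxy)-2-[2-methoxy-4-(methoxymethoxy)-5-(2-methylbut-3-en-2-yl)phenyl]-8-(3-methylbut-2-en-1-yl)-2,3-dihydro-4H-chromen-4-one | C=CC(C)(C)c1cc(C2CC(=O)c3c(OCOC)cc(OCOC)c(CC=C(C)C)c3O2)c(OC)cc1OCOC
F5 | step 13 | (2R)-5,7-bis(methoxymethoxy)-2-[2-methoxy-4-(methoxymethoxy)-5-(2-methylbut-3-en-2-yl)phenyl]-8-(3-methylbut-2-en-1-yl)-2,3-dihydro-4H-chromen-4-one | C=CC(C)(C)c1cc([C@H]2CC(=O)c3c(OCOC)cc(OCOC)c(CC=C(C)C)c3O2)c(OC)cc1OCOC
F6 | step 11 | 3,5-bis(methoxymethoxy)phenyl N-(propan-2-yl)carbamate | CC(C)NC(=O)Oc1cc(OCOC)cc(OCOC)c1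
F7 | step 11 | 3,5-bis(methoxymethoxy)-2-(trimethylsilyl)phenyl N-(propan-2-yl)carbamate | CC(C)NC(=O)Oc1cc(OCOC)cc(OCOC)c1[Si](C)(C)C
F8 | step 11 | 3,5-bis(methoxymethoxy)-2-(trimethylsilyl)phenol | Oc1cc(OCOC)cc(OCOC)c1[Si](C)(C)C
F9 | step 11 | trimethyl[2,4-bis(methoxymethoxy)-6-(2-methylbut-3-en-2-yloxy)phenyl]silane | C=CC(C)(C)Oc1cc(OCOC)cc(OCOC)c1[Si](C)(C)C
F10 | step 14 | (2S)-2-[2-methoxy-5-(2-methylbut-3-en-2-yl)-4-(triethylsilyloxy)phenyl]-8-(3-methylbut-2-en-1-yl)-5,7-bis(triethylsilyloxy)-2,3-dihydro-4H-chromen-4-one | C=CC(C)(C)c1cc([C@@H]2CC(=O)c3c(O[Si](CC)(CC)CC)cc(O[Si](CC)(CC)CC)c(CC=C(C)C)c3O2)c(OC)cc1O[Si](CC)(CC)CC
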